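Ring A is the benzo ring (C3a–C7a), ring B the dihydrofuran (O1, C2, C3, C3a, C7a), ring C the 3,4-dimethoxyphenyl ring.
Target 9 ← ester 8 (ester reduction) ← C5 boronate 6 (oxidative Heck with ethyl acrylate 7) ← dihydrobenzofuran 5 (C–H borylation at C5, the only aryl C–H without an ortho substituent).
5 ← racemic fluoro ketone 3: asymmetric hydrogenation with dynamic kinetic resolution sets C2 and C3, and the C2 alkoxide then closes ring B by bonding O1 to C7a of ring A with loss of fluoride.
Enabling feature: C3 lies between the C2 carbonyl and C3a of ring A, so it epimerises under base; the temporary fluorine on C7a, ortho to the side chain, places the C2 oxygen in a 1,5-relationship to the carbon it attacks.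
3 ← α-arylation of ketone 1 with aryl bromide 2 (C3–C3a bond); rings A and C are bought, ring B is the only ring formed.
Key step: step 2

Assumption: the (R)-XylBINAP/(R)-DAIPEN ruthenium catalyst, which reduces simple aryl alkyl ketones to (S)-carbinols, keeps this facial sense with ketone 3; if it were reversed, the mirror-image catalyst would be used.

Step 1
Reactants: 1 1-(3,4-dimethoxyphenyl)propan-1-one; 2 1-bromo-2-fluoro-3-methoxybenzene
Product: 3 rac-1-(3,4-dimethoxyphenyl)-2-(2-fluoro-3-methoxyphenyl)propan-1-one
Conditions: Pd2(dba)3 (1 mol%), Xantphos (2.4 mol%), NaOtBu (1.3 equiv), toluene, 80 °C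
Reagents that add atoms: none
Why: Palladium-catalysed ketone α-arylation (Buchwald–Hartwig type) should join the sodium enolate of 1 to the C–Br carbon of 2 only, because the C–F bond is inert to zerovalent palladium and the tertiary α-carbon formed resists a second arylation, and the new stereocentre is deliberately left racemic.

Step 2
Reactants: 3 rac-1-(3,4-dimethoxyphenyl)-2-(2-fluoro-3-methoxyphenyl)propan-1-one
Product: 5 (2S,3S)-2-(3,4-dimethoxyphenyl)-7-methoxy-3-methyl-2,3-dihydro-1-benzofuran, via (1S,2S)-fluoro alcohol 4 (not isolated)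
Conditions: RuCl2[(R)-xylbinap][(R)-daipen] (0.5 mol%), KOtBu (0.2 equiv), H2 (10 atm), iPrOH, 25 °C; then evaporate, KOtBu (1.3 equiv), DMF, 80 °C
Reagents that add atoms: none
Why: KOtBu enolises 3 reversibly, so the two ketone enantiomers interconvert fast, while the ruthenium hydride/amine catalyst (Noyori-type outer-sphere hydrogenation) delivers hydride to the Re face of the aryl ketone and does so fastest for the (S)-ketone, in which this face is also the Felkin–Anh face (hydride anti to the ring-A aryl on C3), so that dynamic kinetic resolution should funnel the racemate into the (1S,2S)-alkoxide of 4. After removal of 2-propanol the potassium alkoxide attacks C7a of ring A in a nucleophilic aromatic substitution (addition–elimination through a Meisenheimer-type state) and expels fluoride, which closes ring B in a 5-exo-trig mode and forms the O1–C7a bond. The closest known reaction types are the asymmetric hydrogenation of racemic α-aryl ketones with dynamic kinetic resolution and the base-mediated cyclisation of 2-(2-fluoroaryl)ethanols to 2,3-dihydrobenzofurans. C2 is set by catalyst control of the carbonyl face and C3 by the resolution coupled to it, and neither centre is touched in the ring closure because the C2–O bond is kept, so the anti alcohol should give the trans (2S,3S) ring. The step needs reduction to be complete before any cyclisation and closure without elimination: the unactivated C–F bond should not react with the enolate at 25 °C, and only a slight excess of base is used in the second stage to avoid base-induced reopening of ring B.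

Step 3
Reactants: 5 (2S,3S)-2-(3,4-dimethoxyphenyl)-7-methoxy-3-methyl-2,3-dihydro-1-benzofuran
Product: 6 2-[(2S,3S)-2-(3,4-dimethoxyphenyl)-7-methoxy-3-methyl-2,3-dihydro-1-benzofuran-5-yl]-4,4,5,5-tetramethyl-1,3,2-dioxaborolane
Conditions: [Ir(OMe)(cod)]2 (1.5 mol%), 4,4'-di-tert-butyl-2,2'-bipyridine (3 mol%), B2pin2 (1.0 equiv), THF, 65 °C
Reagents that add atoms: bis(pinacolato)diboron, CC1(C)OB(OC1(C)C)B1OC(C)(C)C(C)(C)O1
Why: Iridium-catalysed aromatic C–H borylation is governed by sterics, and since C5–H of ring A is the only aryl C–H in 5 without an ortho substituent (C4–H, C6–H and all three C–H bonds of ring C are flanked), the boryl group should enter at C5 without touching either stereocentre.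

Step 4
Reactants: 6 2-[(2S,3S)-2-(3,4-dimethoxyphenyl)-7-methoxy-3-methyl-2,3-dihydro-1-benzofuran-5-yl]-4,4,5,5-tetramethyl-1,3,2-dioxaborolane; 7 ethyl acrylate
Product: 8 ethyl (2E)-3-[(2S,3S)-2-(3,4-dimethoxyphenyl)-7-methoxy-3-methyl-2,3-dihydro-1-benzofuran-5-yl]prop-2-enoate
Conditions: Pd(OAc)2 (5 mol%), 2,9-dimethyl-1,10-phenanthroline (6 mol%), O2 (1 atm), DMF, 50 °C
Reagents that add atoms: none
Why: In this oxidative boron Heck (Mizoroki–Heck-type) reaction, transmetalation of the aryl boronate to divalent palladium, syn insertion of the acrylate and syn β-hydride elimination should give the (E)-cinnamate, while oxygen returns zerovalent palladium to the divalent state.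

Step 5
Reactants: 8 ethyl (2E)-3-[(2S,3S)-2-(3,4-dimethoxyphenyl)-7-methoxy-3-methyl-2,3-dihydro-1-benzofuran-5-yl]prop-2-enoate
Product: 9 (2E)-3-[(2S,3S)-2-(3,4-dimethoxyphenyl)-7-methoxy-3-methyl-2,3-dihydro-1-benzofuran-5-yl]prop-2-en-1-ol
Conditions: iBu2AlH (2.5 equiv), CH2Cl2, −78 to 0 °C; aqueous potassium sodium tartrate
Reagents that add atoms: none
Why: 1,2-Reduction of the α,β-unsaturated ester with diisobutylaluminium hydride at low temperature should give the (E)-allylic alcohol and leave the alkene geometry, the aryl ethers and both stereocentres unchanged.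

Compound list
1 | 1-(3,4-dimethoxyphenyl)propan-1-one | CCC(=O)c1ccc(OC)c(OC)c1 | starting material
2 | 1-bromo-2-fluoro-3-methoxybenzene | COc1cccc(Br)c1F | starting material
3 | rac-1-(3,4-dimethoxyphenyl)-2-(2-fluoro-3-methoxyphenyl)propan-1-one | COc1ccc(C(=O)C(C)c2cccc(OC)c2F)cc1OC | intermediate
4 | (1S,2S)-1-(3,4-dimethoxyphenyl)-2-(2-fluoro-3-methoxyphenyl)propan-1-ol (formed as its potassium alkoxide, not isolated) | COc1ccc([C@@H](O)[C@H](c2c(F)c(OC)ccc2)C)cc1OC | intermediate
5 | (2S,3S)-2-(3,4-dimethoxyphenyl)-7-methoxy-3-methyl-2,3-dihydro-1-benzofuran | COc1ccc([C@H]2Oc3c(OC)cccc3[C@@H]2C)cc1OC | intermediate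
6 | 2-[(2S,3S)-2-(3,4-dimethoxyphenyl)-7-methoxy-3-methyl-2,3-dihydro-1-benzofuran-5-yl]-4,4,5,5-tetramethyl-1,3,2-dioxaborolane | COc1ccc([C@H]2Oc3c(OC)cc(B4OC(C)(C)C(C)(C)O4)cc3[C@@H]2C)cc1OC | intermediate
7 | ethyl acrylate | C=CC(=O)OCC | starting material
8 | ethyl (2E)-3-[(2S,3S)-2-(3,4-dimethoxyphenyl)-7-methoxy-3-methyl-2,3-dihydro-1-benzofuran-5-yl]prop-2-enoate | COc1ccc([C@H]2Oc3c(OC)cc(/C=C/C(=O)OCC)cc3[C@@H]2C)cc1OC | intermediate
9 | (2E)-3-[(2S,3S)-2-(3,4-dimethoxyphenyl)-7-methoxy-3-methyl-2,3-dihydro-1-benzofuran-5-yl]prop-2-en-1-ol | COc1ccc([C@H]2Oc3c(OC)cc(/C=C/CO)cc3[C@@H]2C)cc1OC | target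

Total step count: 5. Longest linear sequence: 5 steps (1 or 2 to 9).

Steps most likely to fail

Step 2. Fluoride displacement at C7a, which is flanked by the C7 methoxy group and the side chain and carries no acceptor, may be slower than base-induced degradation such as β-elimination reopening ring B; incomplete racemisation of the ketone during hydrogenation would also lower the diastereomeric purity. The fallback replaces the addition–elimination by a palladium-catalysed C–O coupling, sets out from compound 1 and returns at compound 5. Ketone 1 would be arylated as in step 1 with commercially available 1-bromo-2-chloro-3-methoxybenzene, at the C–Br bond only, to give rac-2-(2-chloro-3-methoxyphenyl)-1-(3,4-dimethoxyphenyl)propan-1-one F1. Hydrogenation with the same ruthenium catalyst and KOtBu in iPrOH, with isolation, should give (1S,2S)-2-(2-chloro-3-methoxyphenyl)-1-(3,4-dimethoxyphenyl)propan-1-ol F2. Intramolecular etherification (Pd(OAc)2, 2-(di-tert-butylphosphino)-1,1'-binaphthyl, Cs2CO3, toluene, 80 °C) would then close ring B by C–O reductive elimination to give compound 5.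

Step 3. Borylation may run on to a second C–H bond (C5' of ring C, ortho to a methoxy group) or be slowed by the electron-rich arene, giving mixtures. The fallback installs the C5 handle before ring C is present, sets out from compound 2 and returns at compound 8. Compound 2, whose only unhindered C–H is the one para to fluorine, would be borylated ([Ir(OMe)(cod)]2, 4,4'-di-tert-butyl-2,2'-bipyridine, B2pin2, THF) to 2-(3-bromo-4-fluoro-5-methoxyphenyl)-4,4,5,5-tetramethyl-1,3,2-dioxaborolane F3. Without isolation, CuCl2 in aqueous methanol would convert this into 1-bromo-5-chloro-2-fluoro-3-methoxybenzene F4. α-Arylation of 1 with F4 as in step 1, at the C–Br bond only, should give rac-2-(5-chloro-2-fluoro-3-methoxyphenyl)-1-(3,4-dimethoxyphenyl)propan-1-one F5. The conditions of step 2 should lead, through (1S,2S)-2-(5-chloro-2-fluoro-3-methoxyphenyl)-1-(3,4-dimethoxyphenyl)propan-1-ol F6, to (2S,3S)-5-chloro-2-(3,4-dimethoxyphenyl)-7-methoxy-3-methyl-2,3-dihydro-1-benzofuran F7. A Mizoroki–Heck reaction of this aryl chloride with ethyl acrylate 7 (Pd2(dba)3, P(t-Bu)3, Cs2CO3, dioxane, 100 °C) would give compound 8.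

Step 4. Protodeboronation and oxidative homocoupling of the electron-rich aryl boronate may outrun alkene insertion under the oxidative conditions. The fallback changes to a classical halide-based Heck reaction, sets out from compound 6 and returns at compound 8. Ipso-bromodeboronation of 6 (CuBr2, MeOH/H2O, 80 °C) should give (2S,3S)-5-bromo-2-(3,4-dimethoxyphenyl)-7-methoxy-3-methyl-2,3-dihydro-1-benzofuran F8. A Mizoroki–Heck reaction of F8 with ethyl acrylate 7 under zerovalent palladium catalysis (Pd(OAc)2, P(o-tol)3, NaOAc, DMF, 110 °C) would give compound 8.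

Further compounds
F1 | step 2 | rac-2-(2-chloro-3-methoxyphenyl)-1-(3,4-dimethoxyphenyl)propan-1-one | COc1ccc(C(=O)C(C)c2cccc(OC)c2Cl)cc1OC
F2 | step 2 | (1S,2S)-2-(2-chloro-3-methoxyphenyl)-1-(3,4-dimethoxyphenyl)propan-1-ol | COc1ccc([C@@H](O)[C@H](c2c(Cl)c(OC)ccc2)C)cc1OC
F3 | step 3 | 2-(3-bromo-4-fluoro-5-methoxyphenyl)-4,4,5,5-tetramethyl-1,3,2-dioxaborolane | COc1cc(B2OC(C)(C)C(C)(C)O2)cc(Br)c1F
F4 | step 3 | 1-bromo-5-chloro-2-fluoro-3-methoxybenzene | COc1cc(Cl)cc(Br)c1F
F5 | step 3 | rac-2-(5-chloro-2-fluoro-3-methoxyphenyl)-1-(3,4-dimethoxyphenyl)propan-1-one | COc1ccc(C(=O)C(C)c2cc(Cl)cc(OC)c2F)cc1OC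
F6 | step 3 | (1S,2S)-2-(5-chloro-2-fluoro-3-methoxyphenyl)-1-(3,4-dimethoxyphenyl)propan-1-ol | COc1ccc([C@@H](O)[C@H](c2c(F)c(OC)cc(Cl)c2)C)cc1OC
F7 | step 3 | (2S,3S)-5-chloro-2-(3,4-dimethoxyphenyl)-7-methoxy-3-methyl-2,3-dihydro-1-benzofuran | COc1ccc([C@H]2Oc3c(OC)cc(Cl)cc3[C@@H]2C)cc1OC
F8 | step 4 | (2S,3S)-5-bromo-2-(3,4-dimethoxyphenyl)-7-methoxy-3-methyl-2,3-dihydro-1-benzofuran | COc1ccc([C@H]2Oc3c(OC)cc(Br)cc3[C@@H]2C)cc1OC
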